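**Plan**

1. Retrosynthesis: the C2=C3 double bond and the free C4 hydroxyl are traced to a saturated ketone with a trans-isopropylidene acetal on O3/O4 (β-elimination retron). The ring bond C5–C6 is then cut (Reformatsky/aldol retron) to an acyclic α-iodomethyl ketone that also holds the C5 ketone. Last are cut the bond from C5 to the side chain (Grignard/aldehyde), the C1–C2 bond (acetylide/triflate) and the side-chain bond C15'–C16' (acetylide/bromide).
2. Enabling feature: in the cyclohexenone ring the carbonyl C1 is β to the tertiary carbinol C5, with only the methylene C6 between them, and the C4 hydroxyl is γ to C1. C6 can therefore be made the single nucleophilic carbon of a 1,5-dicarbonyl chain, and an extra oxygen on C3, tied to O4 as a temporary trans-dioxolane ring, can be expelled afterwards.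
3. Forward: the C19 side chain (steps 1–3) and the C2–C5 core from L-threitol acetonide, extended by C1/C6 from an acetylide (steps 4–7), are joined in step 8. The alkyne becomes the iodomethyl ketone (steps 10–11), the only carbocycle closes in step 12, and step 13 opens the dioxolane to release the enone and the C4 hydroxyl without a separate deprotection.
4. Stereochemistry: C4 (R) comes from L-tartaric acid as L-threitol acetonide and is never exposed to base as an enolisable ene-dione. C5 (S) is set in the ring closure by the trans-fused dioxolane and the samarium chelate. The E double bond comes from Na/NH3 reduction of an alkyne.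

Key step: step 12

Remark: ring atoms are numbered C1 (carbonyl) to C6 as in (4R,5S)-4,5-dihydroxy-5-[(16E)-nonadec-16-en-1-yl]cyclohex-2-en-1-one; the given SMILES defines the two hydroxyls as cis.

**Route**

Step 1
Reactants: 1 15-bromopentadecan-1-ol; 2 but-1-yne
Product: 4 nonadec-16-yn-1-ol, via lithium but-1-yn-1-ide 3 (not isolated)
Conditions: 2 (3 equiv), n-BuLi (2.5 equiv), THF, −78 to 0 °C; then 1, DMPU, 0 °C to rt; aq. NH4Cl
Reagents that add atoms: none
Why: SN2 alkylation of a lithium acetylide by a primary bromide; the first equivalent of 3 only converts the hydroxyl into an inert lithium alkoxide.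

Step 2
Reactants: 4 nonadec-16-yn-1-ol
Product: 5 (16E)-nonadec-16-en-1-ol
Conditions: Na, NH3(l), THF, −33 °C; NH4Cl
Reagents that add atoms: none
Why: Dissolving-metal reduction of an isolated internal alkyne; the trans-vinyl anion is protonated, so the E-alkene of the side chain should result.

Step 3
Reactants: 5 (16E)-nonadec-16-en-1-ol
Product: 6 (3E)-19-bromononadec-3-ene
Conditions: CBr4, PPh3, CH2Cl2, 0 °C
Reagents that add atoms: tetrabromomethane, BrC(Br)(Br)Br
Why: Appel reaction of a primary alcohol; the isolated alkene is inert.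

Step 4
Reactants: 7 [(4S,5S)-2,2-dimethyl-1,3-dioxolane-4,5-diyl]dimethanol
Product: 8 [(4S,5S)-5-({[tert-butyl(dimethyl)silyl]oxy}methyl)-2,2-dimethyl-1,3-dioxolan-4-yl]methanol
Conditions: NaH (1.0 equiv), THF, 0 °C to rt; then TBSCl (1.0 equiv)
Reagents that add atoms: tert-butyl(chloro)dimethylsilane, CC(C)(C)[Si](C)(C)Cl
Why: Monosilylation of a C2-symmetric diol through its sparingly soluble monosodium alkoxide; the hydroxyls are homotopic, so one compound should form and no stereocentre is touched.

Step 5
Reactants: 8 mono-TBS ether; 9 lithium (trimethylsilyl)acetylide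
Product: 11 tert-butyl(dimethyl){[(4S,5S)-2,2-dimethyl-5-[3-(trimethylsilyl)prop-2-yn-1-yl]-1,3-dioxolan-4-yl]methoxy}silane, via primary triflate 10 (not isolated)
Conditions: Tf2O, 2,6-lutidine, CH2Cl2, −78 °C; then 9 (3 equiv, THF), DMPU, −78 to −20 °C
Reagents that add atoms: none
Why: SN2 displacement of a primary triflate by a lithium acetylide, the leaving group of choice at a primary carbon with a β-oxygen where sulfonates and iodides tend to eliminate; the two acetylide carbons become C1 and C6.

Step 6
Reactants: 11 silyl-protected alkyne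
Product: 12 [(4S,5S)-2,2-dimethyl-5-(prop-2-yn-1-yl)-1,3-dioxolan-4-yl]methanol
Conditions: TBAF (2.5 equiv), THF, 0 °C to rt
Reagents that add atoms: none
Why: Fluoride cleaves both the O–Si and the C(sp)–Si bond; the acetonide is stable to these conditions.

Step 7
Reactants: 12 alkynol
Product: 13 (4R,5S)-2,2-dimethyl-5-(prop-2-yn-1-yl)-1,3-dioxolane-4-carbaldehyde
Conditions: Dess–Martin periodinane, CH2Cl2, 0 °C to rt; aq. NaHCO3/Na2S2O3 work-up; used crude
Reagents that add atoms: none
Why: Dess–Martin oxidation under non-basic conditions; the trans-dioxolane is the more stable arrangement, so the α-centre (future C4) should hold.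

Step 8
Reactants: 13 aldehyde; 6 (3E)-19-bromononadec-3-ene
Product: 15 (17E)-1-[(4S,5S)-2,2-dimethyl-5-(prop-2-yn-1-yl)-1,3-dioxolan-4-yl]icos-17-en-1-ol (both C1 epimers), via (16E)-nonadec-16-en-1-ylmagnesium bromide 14 (not isolated)
Conditions: 6, Mg, THF, 40 °C; then 13, THF, −78 to −30 °C; aq. NH4Cl
Reagents that add atoms: none
Why: Grignard addition to an aldehyde; at low temperature addition outruns deprotonation of the terminal alkyne, and the new carbinol centre needs no control because step 9 removes it.

Step 9
Reactants: 15 carbinol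
Product: 16 (17E)-1-[(4R,5S)-2,2-dimethyl-5-(prop-2-yn-1-yl)-1,3-dioxolan-4-yl]icos-17-en-1-one
Conditions: Dess–Martin periodinane, CH2Cl2, rt
Reagents that add atoms: none
Why: Dess–Martin oxidation to the C5 ketone; the α-centre stays in the stable trans arrangement.

Step 10
Reactants: 16 alkynyl ketone
Product: 17 (17E)-1-[(4R,5S)-5-(3-iodoprop-2-yn-1-yl)-2,2-dimethyl-1,3-dioxolan-4-yl]icos-17-en-1-one
Conditions: N-iodosuccinimide, AgNO3 (10 mol%), acetone, rt, dark
Reagents that add atoms: N-iodosuccinimide, O=C1CCC(=O)N1I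
Why: Silver-catalysed iodination of a terminal alkyne through the silver acetylide; without acid or water the E-alkene and the ketone should not react.

Step 11
Reactants: 17 iodoalkyne
Product: 18 (17E)-1-[(4R,5S)-5-(3-iodo-2-oxopropyl)-2,2-dimethyl-1,3-dioxolan-4-yl]icos-17-en-1-one
Conditions: Ph3PAuNTf2 (3 mol%), H2O (3 equiv), 1,2-dichloroethane, rt
Reagents that add atoms: water, O
Why: Gold-catalysed Markovnikov hydration of a haloalkyne; water adds at the carbon remote from iodine (C1), giving the α-iodomethyl ketone under neutral conditions that spare acetonide, alkene and C4.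

Step 12
Reactants: 18 α-iodomethyl ketone
Product: 20 (3aS,7S,7aR)-7-hydroxy-2,2-dimethyl-7-[(16E)-nonadec-16-en-1-yl]hexahydro-1,3-benzodioxol-5-one (trans-fused acetonide on O3/O4, tertiary hydroxyl cis to O4), via diiodosamarium enolate 19 (not isolated)
Conditions: SmI2 (2.2 equiv, 0.1 M in THF) added slowly to 18, THF, −78 °C; pH 7 buffer
Reagents that add atoms: none
Why: Two single-electron transfers from SmI2 (divalent samarium) cleave the C–I bond and give the O-bound trivalent samarium enolate 19, nucleophilic at C6 only, so the former electrophile C6 adds to the electrophilic C5 ketone carbon (polarity reversal); the closest known reaction type is the SmI2-promoted intramolecular Reformatsky-type aldol of α-halo ketones. The carbocycle closes in the 6-(enolendo)-exo-trig mode. C5 is controlled by the trans-fused dioxolane on C3/C4, which holds both ring oxygens equatorial in a chair transition state: C6 attacks anti to the C4–O bond (Felkin–Anh), the long chain sits equatorial and the carbonyl oxygen axial, where samarium bridges it to the enolate oxygen (Zimmerman–Traxler-like chelate), and axial C5–O next to equatorial C4–O is the cis (4R,5S) arrangement. The step needs regioselectivity (enolate only at C6), chemoselectivity (C–I before the α-alkoxy ketone) and retention of C4: the iodide fixes the enolate site, no base is present to enolise C2, C4 or the chain α-carbon or to expel the C3 oxygen, and slow addition at −78 °C leaves no excess reductant for ketyl formation at C5.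

Step 13
Reactants: 20 bicyclic aldol
Product: 21 (4R,5S)-4,5-dihydroxy-5-[(16E)-nonadec-16-en-1-yl]cyclohex-2-en-1-one
Conditions: DBU (0.5 equiv), CH2Cl2, −20 to 0 °C; AcOH quench
Reagents that add atoms: none
Why: E1cB elimination: enolisation towards C2 expels the strained trans-fused acetal oxygen on C3, and the hemiketal alkoxide then loses acetone, so the C2=C3 enone and the free C4 hydroxyl appear together while the tertiary C5 hydroxyl (poor leaving group) stays; no stereocentre is touched.

**Compound list**

1 | 15-bromopentadecan-1-ol | OCCCCCCCCCCCCCCCBr | starting material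
2 | but-1-yne | CCC#C | starting material
3 | lithium but-1-yn-1-ide (formed in the flask) | [Li]C#CCC | intermediate
4 | nonadec-16-yn-1-ol | CCC#CCCCCCCCCCCCCCCCO | intermediate
5 | (16E)-nonadec-16-en-1-ol | CC/C=C/CCCCCCCCCCCCCCCO | intermediate
6 | (3E)-19-bromononadec-3-ene | CC/C=C/CCCCCCCCCCCCCCCBr | intermediate
7 | [(4S,5S)-2,2-dimethyl-1,3-dioxolane-4,5-diyl]dimethanol ((+)-2,3-O-isopropylidene-L-threitol) | OC[C@@H]1OC(C)(C)O[C@H]1CO | starting material
8 | [(4S,5S)-5-({[tert-butyl(dimethyl)silyl]oxy}methyl)-2,2-dimethyl-1,3-dioxolan-4-yl]methanol | CC(C)(C)[Si](C)(C)OC[C@@H]1OC(C)(C)O[C@H]1CO | intermediate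
9 | lithium (trimethylsilyl)acetylide (solution in THF) | C[Si](C)(C)C#C[Li] | starting material
10 | [(4S,5S)-5-({[tert-butyl(dimethyl)silyl]oxy}methyl)-2,2-dimethyl-1,3-dioxolan-4-yl]methyl trifluoromethanesulfonate (formed in the flask) | CC(C)(C)[Si](C)(C)OC[C@@H]1OC(C)(C)O[C@H]1COS(=O)(=O)C(F)(F)F | intermediate
11 | tert-butyl(dimethyl){[(4S,5S)-2,2-dimethyl-5-[3-(trimethylsilyl)prop-2-yn-1-yl]-1,3-dioxolan-4-yl]methoxy}silane | CC(C)(C)[Si](C)(C)OC[C@@H]1OC(C)(C)O[C@H]1CC#C[Si](C)(C)C | intermediate
12 | [(4S,5S)-2,2-dimethyl-5-(prop-2-yn-1-yl)-1,3-dioxolan-4-yl]methanol | OC[C@@H]1OC(C)(C)O[C@H]1CC#C | intermediate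
13 | (4R,5S)-2,2-dimethyl-5-(prop-2-yn-1-yl)-1,3-dioxolane-4-carbaldehyde | O=C[C@@H]1OC(C)(C)O[C@H]1CC#C | intermediate
14 | (16E)-nonadec-16-en-1-ylmagnesium bromide (formed in the flask) | CC/C=C/CCCCCCCCCCCCCCC[Mg]Br | intermediate
15 | (17E)-1-[(4S,5S)-2,2-dimethyl-5-(prop-2-yn-1-yl)-1,3-dioxolan-4-yl]icos-17-en-1-ol, both epimers at C1 | CC/C=C/CCCCCCCCCCCCCCCC(O)[C@@H]1OC(C)(C)O[C@H]1CC#C | intermediate
16 | (17E)-1-[(4R,5S)-2,2-dimethyl-5-(prop-2-yn-1-yl)-1,3-dioxolan-4-yl]icos-17-en-1-one | CC/C=C/CCCCCCCCCCCCCCCC(=O)[C@@H]1OC(C)(C)O[C@H]1CC#C | intermediate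
17 | (17E)-1-[(4R,5S)-5-(3-iodoprop-2-yn-1-yl)-2,2-dimethyl-1,3-dioxolan-4-yl]icos-17-en-1-one | CC/C=C/CCCCCCCCCCCCCCCC(=O)[C@@H]1OC(C)(C)O[C@H]1CC#CI | intermediate
18 | (17E)-1-[(4R,5S)-5-(3-iodo-2-oxopropyl)-2,2-dimethyl-1,3-dioxolan-4-yl]icos-17-en-1-one | CC/C=C/CCCCCCCCCCCCCCCC(=O)[C@@H]1OC(C)(C)O[C@H]1CC(=O)CI | intermediate
19 | diiodosamarium enolate of 18 at C1/C6, O-bound trivalent samarium (formed in the flask) | CC/C=C/CCCCCCCCCCCCCCCC(=O)[C@@H]1OC(C)(C)O[C@H]1CC(=C)O[Sm](I)I | intermediate
20 | (3aS,7S,7aR)-7-hydroxy-2,2-dimethyl-7-[(16E)-nonadec-16-en-1-yl]hexahydro-1,3-benzodioxol-5-one | CC/C=C/CCCCCCCCCCCCCCC[C@]1(O)CC(=O)C[C@@H]2OC(C)(C)O[C@@H]12 | intermediate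
21 | (4R,5S)-4,5-dihydroxy-5-[(16E)-nonadec-16-en-1-yl]cyclohex-2-en-1-one | CC/C=C/CCCCCCCCCCCCCCC[C@]1(O)CC(=O)C=C[C@H]1O | target

**Step count**

Total: 13 steps. Longest linear sequence: 10 steps (steps 4 to 13 from 7); the side-chain branch (steps 1 to 3) enters at step 8.

**Steps most likely to fail**

1. Step 12. The samarium enolate may be protonated before it closes the ring (net loss of iodine), excess reductant may cleave the C4–O bond next to the C5 ketone, or the facial selectivity at C5 may be insufficient. The fallback sets out from 18: reductive silylation (Zn dust, Me3SiCl, TMEDA, Et2O, 0 °C) should give the trimethylsilyl enol ether F1, with the enol double bond again fixed at C1=C6. An intramolecular Mukaiyama aldol (BF3·OEt2, CH2Cl2, −78 °C, aqueous work-up) then closes C5–C6 through an open, Lewis-acid-bound transition state under the same ring-fusion control, and the route is rejoined at 20.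

2. Step 13. Departure of the equatorial acetal oxygen may be slow, so that loss of the tertiary C5 hydroxyl (followed by aromatisation to the alkylhydroquinone) or retro-aldol opening competes. The fallback sets out from 20: hydrolysis of the acetal (80% aq. AcOH, rt) should give the triol F2. Acetylation of the two secondary hydroxyls (Ac2O, pyridine, DMAP, 0 °C) gives the diacetate F3, in which the leaving group on C3 is acyclic and free to become axial. Et3N in CH2Cl2 then eliminates the C3 acetate to give the enone acetate F4, and K2CO3 in MeOH at 0 °C removes the remaining acetate, rejoining the route at 21.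

3. Step 11. Hydration of the hindered haloalkyne may stall or proceed with loss of iodine, and the light-sensitive α-iodoketone may decompose under the Lewis-acidic gold catalyst. The fallback sets out from 16 and bypasses 17: gold-catalysed Markovnikov addition of acetic acid to the terminal alkyne (Ph3PAuCl/AgPF6, AcOH, toluene, rt) should give the enol acetate F5. N-iodosuccinimide in dry MeCN at 0 °C then iodinates the enol carbon C6 and transfers the acetyl group to succinimide, and the route is rejoined at 18.

**Further compounds**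

F1 | step 12 | (17E)-1-[(4R,5S)-2,2-dimethyl-5-{2-[(trimethylsilyl)oxy]prop-2-en-1-yl}-1,3-dioxolan-4-yl]icos-17-en-1-one | CC/C=C/CCCCCCCCCCCCCCCC(=O)[C@@H]1OC(C)(C)O[C@H]1CC(=C)O[Si](C)(C)C
F2 | step 13 | (3S,4R,5S)-3,4,5-trihydroxy-3-[(16E)-nonadec-16-en-1-yl]cyclohexan-1-one | CC/C=C/CCCCCCCCCCCCCCC[C@]1(O)CC(=O)C[C@H](O)[C@H]1O
F3 | step 13 | (1S,2R,3S)-3-hydroxy-3-[(16E)-nonadec-16-en-1-yl]-5-oxocyclohexane-1,2-diyl diacetate | CC/C=C/CCCCCCCCCCCCCCC[C@]1(O)CC(=O)C[C@H](OC(C)=O)[C@H]1OC(C)=O
F4 | step 13 | (1R,6S)-6-hydroxy-6-[(16E)-nonadec-16-en-1-yl]-4-oxocyclohex-2-en-1-yl acetate | CC/C=C/CCCCCCCCCCCCCCC[C@]1(O)CC(=O)C=C[C@H]1OC(C)=O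
F5 | step 11 | 3-[(4S,5R)-5-[(17E)-icos-17-enoyl]-2,2-dimethyl-1,3-dioxolan-4-yl]prop-1-en-2-yl acetate | CC/C=C/CCCCCCCCCCCCCCCC(=O)[C@@H]1OC(C)(C)O[C@H]1CC(=C)OC(C)=O
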